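## The problem

The target is a diaryl ether in which both carbons of the C–O–C bridge are buried. Ring A C2 sits between the C1 carboxyl and the C3 hydroxyl, and ring B C2 sits next to the C1 carboxyl, which is itself flanked by the C6 hydroxyl. Ring A carries five different substituents (C1 CO2H, C2 O-aryl, C3 OH, C4 Cl, C5 OMe), so each must be placed by a regiochemically decisive reaction. The chlorine lies between two oxygens, where electrophilic chlorination is unreliable. The adjacent oxygens at ring A C2 and C3 must be told apart, because one becomes the ether and the other stays a free phenol. There are no stereocentres, so every difficulty is one of regiochemistry and chemoselectivity. The sensitive features are the two 2-aryloxybenzoic acid units (xanthone formation under dehydrating acid), the electron-rich phenolic rings (oxidation, halogenation) and the aryl chloride (hydrogenolysis). The enabling feature is on ring B: ether oxygen at C2, carboxyl at C1 and hydroxyl at C6 stand on three contiguous carbons. That is the pattern left when a nucleophile and then an electrophile add across the C1–C2 bond of a benzyne that bears an alkoxy group at C6.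

## Retrosynthesis

**Target 24 back to 22.** No skeletal bond is cut. The ring A carboxyl of 24 is taken back to the aldehyde of 23, and 23 to the fully masked acid 22 (dioxolane at ring A C1, methoxymethyl ethers at ring A C3 and ring B C6). The reason lies in the key step: an ester or aldehyde on ring A would be attacked by the aryl anion formed next to the ether oxygen and give a xanthone or xanthenol, whereas an acetal offers it nothing. The forward reactions must release three acetal-type groups with one acid treatment and oxidise an aryl aldehyde in the presence of free phenols.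

**22 back to 8, 17 and 18.** Two bonds are cut together: ring A oxygen to ring B C2, and ring B C1 to the carboxyl carbon. The neighbouring disconnection, a copper-mediated or addition–elimination ether synthesis between phenol 8 and a 2-halo-6-alkoxybenzoate, would join two di-ortho-substituted partners, which is where such couplings are weakest. An aryne is largely indifferent to hindrance, and here it also delivers the carboxyl from carbon dioxide 18 in the same operation. The precursors are two separate benzene building blocks, phenol 8 and silylaryl triflate 17. The forward reaction must be free of proton sources, must add the phenoxide 19 to aryne 20 at the carbon remote from the alkoxy group, and must carboxylate anion 21 faster than anything else.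

**8 back to 5.** The ring A C2–O bond is cut, so the hydroxyl that will become the ether is introduced last, by directed lithiation, borylation and oxidation. A starting material with the C2 oxygen already in place would need that oxygen protected through the lithiation and then freed again. It would also leave the C2 and C3 oxygens of a catechol to be differentiated. Introducing C2–OH last gives the free phenol directly, with the C3 oxygen already a methoxymethyl ether. The forward reaction must metalate C2 (between the dioxolane and the methoxymethoxy group) and not C6 (between the dioxolane and the methoxy group).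

**5 back to 3, 2 and 1.** The C4–Cl bond is cut. In 3, C4 is the carbon between the two ether oxygens, the most acidic position of a 1,3-dialkoxyarene, so lithiation and chlorination put the halogen where electrophilic chlorination would not. Ether 3 comes from phenol 2 by O-alkylation, and 2 from the aldehyde 1 by acetalisation. The acetal is made first so that the acid-labile methoxymethyl ether never meets the acid catalyst.

**17 back to 15, 11, 10 and 9.** The triflate O–S bond and the aryl–silicon bond are cut. The silicon is placed between the two oxygens of carbamate 11 by directed lithiation. Carbamate 11 comes from the mono-protected resorcinol 10, and 10 from orcinol 9. The N-isopropyl carbamate is chosen because it directs metalation strongly and is removed by mild base, so carbamate cleavage and triflation of 15 can share one flask.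

## Roads not taken

**Alternative 1:** Ring A is cut at C1–C2 back to the acyclic triketo ester A1, which already carries the ring B aryloxy group on C7. In the forward step base folds A1 so that C7 adds to the C2 ketone; loss of water and enolisation give the resorcinol A2.
- Merits: the hindered aryl–oxygen bond is made early as an ordinary alkyl aryl ether, ring B arrives complete, and every reaction type is known. On precedent this is better than the chosen plan.
- Weak points: C7 is the least acidic methylene of A1, since C3 and C5 each lie between two carbonyls. The polyanion therefore has easier options, such as pyranone formation or attack of C5 on the ester. A2 still lacks the C4 chlorine and the C5 methyl ether. Chlorination at C4, between two oxygens, must compete with ring A C6 and with the activated C3 and C5 positions of ring B. The benzyl ether must later be removed beside an aryl chloride.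
- Comparison: the chosen plan places the chlorine by directed metalation before the rings are joined and needs no late electrophilic substitution. Against this it has to set one untested bond-forming step.

**Alternative 2:** Ring B is cut at C5–C6 back to the dienylidene malonate A3, made from the same phenol 8. Base removes a proton from a terminal methyl group, the carbanion acylates on one malonate ester, and tautomerisation gives the salicylate A4.
- Merits: ring A chemistry is identical to the chosen plan, the ring B substitution pattern is fixed by connectivity with no regiochemical question, there is no aryne, and all steps are known reaction types. In certainty of outcome it is at least as good as the chosen plan.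
- Weak points: A3 is a doubly activated enol ether, so the aryloxide of 8 is a leaving group under the strongly basic conditions of the cyclisation, and the methoxide released can displace it. A4 carries a methyl ester flanked by hydroxyl and aryloxy groups, whose hydrolysis is slow. Several extra steps are needed between 8 and the stage of 22.
- Comparison: the chosen plan offers a one-step union of two short branches and delivers the ring B carboxyl as the free acid. It pays with the risk of the new three-component step.

**Alternative 3:** Ring A is cut to the diazo ketone A5 and the silyl ynol ether A6. Photochemical Wolff rearrangement of A5 gives a vinylketene, which undergoes cycloaddition with A6, electrocyclic opening and six-electron closure to the phenol A7. The silicon at C4 is a placeholder for chlorine.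
- Merits: the whole ring A pattern follows from the polarity of the two components, and ipso-chlorodesilylation would place chlorine exactly at C4. In this respect it equals the chosen plan.
- Weak points: A5 is a push–pull β-aryloxy acrylate bearing a diazoacetyl group, difficult to make and to keep. A6 is a sensitive ynol ether. The arylsilane of A7, ortho to a free phenol, is prone to protodesilylation, and chlorodesilylation must outrun chlorination of ring B. Two methyl esters, one of them hindered, must be hydrolysed, and the benzyl ether must be removed beside the chloride.
- Comparison: the chosen plan gets the same certainty at C4 from two simple metalation steps and avoids diazo chemistry and photolysis. Its own weakness remains the unprecedented trapping step.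

Key step: step 9

## Route

Remark: the target has no stereocentre, so no structure below needs a stereodescriptor.

Step 1
Reactants: 1 3-hydroxy-5-methoxybenzaldehyde
Product: 2 3-(1,3-dioxolan-2-yl)-5-methoxyphenol
Conditions: HOCH2CH2OH, TsOH·H2O (cat.), toluene, reflux, Dean–Stark
Reagents that add atoms: ethylene glycol, OCCO
Why: Acid-catalysed acetalisation with azeotropic removal of water; the meta-hydroxyl is not hydrogen-bonded to the aldehyde and does not interfere, and making the acetal before any methoxymethyl ether exists keeps that group away from acid.

Step 2
Reactants: 2 3-(1,3-dioxolan-2-yl)-5-methoxyphenol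
Product: 3 2-[3-methoxy-5-(methoxymethoxy)phenyl]-1,3-dioxolane
Conditions: NaH, DMF, 0 °C; MOMCl, 0 °C to rt
Reagents that add atoms: chloromethyl methyl ether, COCCl
Why: Williamson-type O-alkylation of the sodium phenoxide under basic conditions that leave the dioxolane untouched; the methoxymethyl ether serves as protecting group and as the strongest metalation director on the ring.

Step 3
Reactants: 3 2-[3-methoxy-5-(methoxymethoxy)phenyl]-1,3-dioxolane
Product: 5 2-[4-chloro-3-methoxy-5-(methoxymethoxy)phenyl]-1,3-dioxolane, via aryllithium 4 (not isolated)
Conditions: n-BuLi, THF, −20 to 0 °C; C2Cl6, −78 °C to rt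
Reagents that add atoms: hexachloroethane, ClC(Cl)(Cl)C(Cl)(Cl)Cl
Why: Directed ortho-metalation; C4 lies between the methoxymethoxy and methoxy oxygens, the doubly activated site of a 1,3-dialkoxyarene, so it should be lithiated in preference to C2 or C6, and aryllithium 4 is chlorinated by hexachloroethane with loss of tetrachloroethene.

Step 4
Reactants: 5 2-[4-chloro-3-methoxy-5-(methoxymethoxy)phenyl]-1,3-dioxolane
Product: 8 3-chloro-6-(1,3-dioxolan-2-yl)-4-methoxy-2-(methoxymethoxy)phenol, via aryllithium 6 (not isolated), via lithium aryltrimethoxyborate 7 (not isolated)
Conditions: s-BuLi, TMEDA, THF, −78 °C; B(OMe)3, −78 °C to rt; 30% H2O2, aq NaOH, 0 °C; pH 7 buffer work-up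
Reagents that add atoms: hydrogen peroxide, OO
Why: Second directed ortho-metalation followed by borylation and peroxide oxidation of the aryl–boron bond; C2 is flanked by the chelating methoxymethoxy group, a stronger director than the methoxy group beside C6, so lithiation should occur at C2, no proton ortho to chlorine remains so the chloride cannot eliminate to an aryne, and the basic oxidation with neutral work-up preserves the acetal.

Step 5
Reactants: 9 orcinol (5-methylbenzene-1,3-diol)
Product: 10 3-(methoxymethoxy)-5-methylphenol
Conditions: NaH (1 equiv), DMF, 0 °C; MOMCl (1 equiv), 0 °C to rt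
Reagents that add atoms: chloromethyl methyl ether, COCCl
Why: Statistical mono-O-alkylation of a symmetrical resorcinol with one equivalent each of base and alkylating agent; unreacted 9 and the bis-ether are separable from 10 and can be recycled.

Step 6
Reactants: 10 3-(methoxymethoxy)-5-methylphenol
Product: 11 3-(methoxymethoxy)-5-methylphenyl N-(propan-2-yl)carbamate
Conditions: i-PrNCO, Et3N (cat.), CH2Cl2, rt
Reagents that add atoms: isopropyl isocyanate, CC(C)N=C=O
Why: Base-catalysed addition of the phenol to the isocyanate gives the N-monoalkyl carbamate, a strong ortho-director that can later be removed by mild base.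

Step 7
Reactants: 11 3-(methoxymethoxy)-5-methylphenyl N-(propan-2-yl)carbamate
Product: 15 3-(methoxymethoxy)-5-methyl-2-(trimethylsilyl)phenyl N-(propan-2-yl)carbamate, via N-silyl carbamate 12 (not isolated), via aryllithium 13 (not isolated), via bis-silylated carbamate 14 (not isolated)
Conditions: TBSOTf, TMEDA, Et2O, 0 °C to rt; n-BuLi, TMEDA, −78 °C; TMSCl, −78 °C to rt; brief cold aq NaHSO4 work-up
Reagents that add atoms: chlorotrimethylsilane, C[Si](C)(C)Cl
Why: Directed ortho-metalation of an in situ N-silylated aryl carbamate; N-silylation blocks N–H deprotonation and isocyanate loss, the proton between the carbamate and methoxymethoxy oxygens is the most acidic on the ring so lithiation and C-silylation occur there, and the N-silyl group falls off on aqueous work-up.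

Step 8
Reactants: 15 3-(methoxymethoxy)-5-methyl-2-(trimethylsilyl)phenyl N-(propan-2-yl)carbamate
Product: 17 3-(methoxymethoxy)-5-methyl-2-(trimethylsilyl)phenyl trifluoromethanesulfonate, via silylphenol 16 (not isolated)
Conditions: DBU, Et2NH, MeCN, 40 °C; then PhNTf2, rt
Reagents that add atoms: N-phenylbis(trifluoromethanesulfonimide), O=S(=O)(N(c1ccccc1)S(=O)(=O)C(F)(F)F)C(F)(F)F
Why: The amidine base removes the carbamate N–H proton, E1cB loss of isopropyl isocyanate (trapped by diethylamine as a urea) releases the phenoxide of 16, and this is O-triflated in the same flask; a standard one-pot route to ortho-silylaryl triflates.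

Step 9
Reactants: 8 3-chloro-6-(1,3-dioxolan-2-yl)-4-methoxy-2-(methoxymethoxy)phenol; 17 3-(methoxymethoxy)-5-methyl-2-(trimethylsilyl)phenyl trifluoromethanesulfonate; 18 carbon dioxide
Product: 22 2-[3-chloro-6-(1,3-dioxolan-2-yl)-4-methoxy-2-(methoxymethoxy)phenoxy]-6-(methoxymethoxy)-4-methylbenzoic acid, via potassium phenoxide 19 (not isolated), via aryne 20 (not isolated), via arylpotassium 21 (not isolated)
Conditions: KH, THF, 0 °C; then CO2 (1 atm), KF, 18-crown-6, slow addition of 17, 0 °C to rt; cold dilute aq HCl to pH 4
Reagents that add atoms: none
Why: Proposed new method: KH converts 8 into the potassium phenoxide 19 with loss of H2, so no O–H proton remains in the flask, and fluoride then attacks silicon in 17 with expulsion of triflate to give aryne 20. Phenoxide 19 adds through oxygen (its ortho and para carbons are all substituted) to the aryne carbon remote from the methoxymethoxy group, the more distorted and more electrophilic terminus, which leaves the negative charge on the carbon next to the inductively withdrawing oxygen. The resulting aryl anion 21, flanked by two oxygens, is captured by CO2 to give the potassium carboxylate, so the aryl–oxygen bond and the C1–carboxyl bond form in one operation. The closest known reaction types are the fluoride-induced three-component coupling of arynes, amines and CO2 to anthranilic acids and the O-arylation of phenols by arynes from ortho-silylaryl triflates; combining a phenoxide nucleophile with CO2 trapping is the untested element. No ring is closed and no stereocentre is formed. The step needs regioselective addition, secured by the alkoxy group adjacent to the aryne, and chemoselective carboxylation of 21, secured by the proton-free medium, by the excess of CO2 and by carrying the ring A carboxyl as a dioxolane that offers the anion no internal electrophile (an ester or aldehyde would lead to a xanthone or xanthenol). Crowding at the phenoxide oxygen should matter little because capture of an aryne has a very low barrier.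

Step 10
Reactants: 22 2-[3-chloro-6-(1,3-dioxolan-2-yl)-4-methoxy-2-(methoxymethoxy)phenoxy]-6-(methoxymethoxy)-4-methylbenzoic acid
Product: 23 2-(3-chloro-6-formyl-2-hydroxy-4-methoxyphenoxy)-6-hydroxy-4-methylbenzoic acid
Conditions: 3 M aq HCl, THF, 40 °C
Reagents that add atoms: water, O
Why: Acid-catalysed hydrolysis of the dioxolane and both methoxymethyl ethers in one operation; the diaryl ether, aryl chloride, methyl ether and carboxylic acid are stable to dilute aqueous acid at this temperature.

Step 11
Reactants: 23 2-(3-chloro-6-formyl-2-hydroxy-4-methoxyphenoxy)-6-hydroxy-4-methylbenzoic acid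
Product: 24 2-(2-carboxy-3-hydroxy-5-methylphenoxy)-4-chloro-3-hydroxy-5-methoxybenzoic acid (target)
Conditions: NaClO2, NaH2PO4, 2-methyl-2-butene (large excess), t-BuOH–THF–H2O, 0 °C to rt
Reagents that add atoms: sodium chlorite (NaClO2), [Na+].[O-]Cl=O
Why: Pinnick oxidation of the aryl aldehyde to the carboxylic acid; the buffer and the excess alkene intercept the hypochlorous acid formed, so the free phenolic rings should not be chlorinated.

## Compound list

1 | 3-hydroxy-5-methoxybenzaldehyde | COc1cc(O)cc(C=O)c1 | starting material
2 | 3-(1,3-dioxolan-2-yl)-5-methoxyphenol | COc1cc(O)cc(C2OCCO2)c1 | intermediate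
3 | 2-[3-methoxy-5-(methoxymethoxy)phenyl]-1,3-dioxolane | COCOc1cc(OC)cc(C2OCCO2)c1 | intermediate
4 | [4-(1,3-dioxolan-2-yl)-2-methoxy-6-(methoxymethoxy)phenyl]lithium | [Li]c1c(OC)cc(C2OCCO2)cc1OCOC | intermediate
5 | 2-[4-chloro-3-methoxy-5-(methoxymethoxy)phenyl]-1,3-dioxolane | COCOc1cc(C2OCCO2)cc(OC)c1Cl | intermediate
6 | [3-chloro-6-(1,3-dioxolan-2-yl)-4-methoxy-2-(methoxymethoxy)phenyl]lithium | [Li]c1c(C2OCCO2)cc(OC)c(Cl)c1OCOC | intermediate
7 | lithium [3-chloro-6-(1,3-dioxolan-2-yl)-4-methoxy-2-(methoxymethoxy)phenyl]trimethoxyborate | [Li+].CO[B-](OC)(OC)c1c(C2OCCO2)cc(OC)c(Cl)c1OCOC | intermediate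
8 | 3-chloro-6-(1,3-dioxolan-2-yl)-4-methoxy-2-(methoxymethoxy)phenol | COc1cc(C2OCCO2)c(O)c(OCOC)c1Cl | intermediate
9 | orcinol (5-methylbenzene-1,3-diol) | Cc1cc(O)cc(O)c1 | starting material
10 | 3-(methoxymethoxy)-5-methylphenol | COCOc1cc(C)cc(O)c1 | intermediate
11 | 3-(methoxymethoxy)-5-methylphenyl N-(propan-2-yl)carbamate | COCOc1cc(C)cc(OC(=O)NC(C)C)c1 | intermediate
12 | 3-(methoxymethoxy)-5-methylphenyl N-[tert-butyl(dimethyl)silyl]-N-(propan-2-yl)carbamate | COCOc1cc(C)cc(OC(=O)N(C(C)C)[Si](C)(C)C(C)(C)C)c1 | intermediate
13 | [2-({[tert-butyl(dimethyl)silyl](propan-2-yl)carbamoyl}oxy)-6-(methoxymethoxy)-4-methylphenyl]lithium | [Li]c1c(OCOC)cc(C)cc1OC(=O)N(C(C)C)[Si](C)(C)C(C)(C)C | intermediate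
14 | 3-(methoxymethoxy)-5-methyl-2-(trimethylsilyl)phenyl N-[tert-butyl(dimethyl)silyl]-N-(propan-2-yl)carbamate | COCOc1cc(C)cc(OC(=O)N(C(C)C)[Si](C)(C)C(C)(C)C)c1[Si](C)(C)C | intermediate
15 | 3-(methoxymethoxy)-5-methyl-2-(trimethylsilyl)phenyl N-(propan-2-yl)carbamate | COCOc1cc(C)cc(OC(=O)NC(C)C)c1[Si](C)(C)C | intermediate
16 | 3-(methoxymethoxy)-5-methyl-2-(trimethylsilyl)phenol (formed as its amidinium phenoxide) | COCOc1cc(C)cc(O)c1[Si](C)(C)C | intermediate
17 | 3-(methoxymethoxy)-5-methyl-2-(trimethylsilyl)phenyl trifluoromethanesulfonate | Cc1cc(OCOC)c([Si](C)(C)C)c(OS(=O)(=O)C(F)(F)F)c1 | intermediate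
18 | carbon dioxide | O=C=O | starting material
19 | potassium 3-chloro-6-(1,3-dioxolan-2-yl)-4-methoxy-2-(methoxymethoxy)phenoxide | [K+].COc1cc(C2OCCO2)c([O-])c(OCOC)c1Cl | intermediate
20 | 3-(methoxymethoxy)-5-methylbenzyne (1,2-didehydro-3-(methoxymethoxy)-5-methylbenzene) | COCOC1=CC(C)=CC#C1 | intermediate
21 | {2-[3-chloro-6-(1,3-dioxolan-2-yl)-4-methoxy-2-(methoxymethoxy)phenoxy]-6-(methoxymethoxy)-4-methylphenyl}potassium | COc1cc(C2OCCO2)c(Oc2cc(C)cc(OCOC)c2[K])c(OCOC)c1Cl | intermediate
22 | 2-[3-chloro-6-(1,3-dioxolan-2-yl)-4-methoxy-2-(methoxymethoxy)phenoxy]-6-(methoxymethoxy)-4-methylbenzoic acid | COc1cc(C2OCCO2)c(Oc2cc(C)cc(OCOC)c2C(=O)O)c(OCOC)c1Cl | intermediate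
23 | 2-(3-chloro-6-formyl-2-hydroxy-4-methoxyphenoxy)-6-hydroxy-4-methylbenzoic acid | COc1cc(C=O)c(Oc2cc(C)cc(O)c2C(=O)O)c(O)c1Cl | intermediate
24 | 2-(2-carboxy-3-hydroxy-5-methylphenoxy)-4-chloro-3-hydroxy-5-methoxybenzoic acid | COc1cc(C(=O)O)c(Oc2cc(C)cc(O)c2C(=O)O)c(O)c1Cl | target

## Step count and least certain steps

Total steps: 11. Longest linear sequence: 7 steps (steps 1–4, 9, 10, 11 from compound 1; the ring B branch, steps 5–8, 9, 10, 11 from compound 9, is equally long).

**Step 9 (key step, proposed new method).** The most likely failure is protonation of aryl anion 21 instead of carboxylation, because the anion is very basic and any adventitious proton source or slow uptake of CO2 diverts it. Two further risks are reversible capture of CO2 by phenoxide 19 (aryl carbonate formation), which slows its addition to the aryne, and addition of the product carboxylate to excess aryne, which is why 17 is added slowly. The fallback uses two known reactions and sets out from 8 and 17. Fluoride-induced O-arylation of the free phenol (CsF, MeCN, rt), in which the phenol itself protonates the aryl anion, should give 2-{4-chloro-5-methoxy-3-(methoxymethoxy)-2-[3-(methoxymethoxy)-5-methylphenoxy]phenyl}-1,3-dioxolane F1 with the same regiochemistry. Directed ortho-lithiation of F1 with n-BuLi in THF at the ring B carbon between the aryloxy and methoxymethoxy oxygens, followed by a CO2 quench, regenerates the same anion and returns to the route at 22.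

**Step 4.** The most likely failure is poor site selectivity of the metalation, that is, lithiation at C6 as well as C2, because both positions are ortho to the dioxolane and differ only in the strength of the flanking oxygen director. Attack of the base on the acetal C–H and protodeboronation before oxidation are lesser concerns. The fallback changes the director and sets out from 2:
- O-carbamoylation (ClCONEt2, NaH) gives 3-(1,3-dioxolan-2-yl)-5-methoxyphenyl diethylcarbamate F2.
- Lithiation between the carbamate and methoxy groups and chlorination (s-BuLi, TMEDA, −78 °C; C2Cl6) give 2-chloro-5-(1,3-dioxolan-2-yl)-3-methoxyphenyl diethylcarbamate F3.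
- The carbamate, the strongest oxygen director, now has only one free ortho position, so lithiation, borylation and peroxide oxidation give 2-chloro-5-(1,3-dioxolan-2-yl)-6-hydroxy-3-methoxyphenyl diethylcarbamate F4.
- Reductive cleavage with LiAlH4 gives 3-chloro-6-(1,3-dioxolan-2-yl)-4-methoxybenzene-1,2-diol F5.
- Mono-alkylation of the more acidic hydroxyl, the one next to chlorine, with MOMCl and one equivalent of K2CO3 returns to the route at 8.

**Step 11 (with step 10).** The most likely failure is electrophilic chlorination or oxidation of the free phenolic rings by hypochlorous acid or chlorine dioxide, since ring B C3 and C5 are activated. In step 10 the freed aldehyde could also cyclise onto ring B under acid. The fallback postpones release of the phenols and sets out from 22: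
- Mild selective hydrolysis of the dioxolane (PPTS, acetone–H2O, rt) gives 2-[3-chloro-6-formyl-4-methoxy-2-(methoxymethoxy)phenoxy]-6-(methoxymethoxy)-4-methylbenzoic acid F6.
- Pinnick oxidation gives 2-[2-carboxy-3-(methoxymethoxy)-5-methylphenoxy]-4-chloro-5-methoxy-3-(methoxymethoxy)benzoic acid F7.
- Aqueous HCl in THF then removes both methoxymethyl groups and returns to the route at 24.

**Step 5.** The most likely failure is over-alkylation, because the second hydroxyl of 9 is as reactive as the first and the mixture is statistical. The fallback replaces statistical protection by exhaustive acylation and a self-limiting cleavage, and sets out from 9: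
- Excess i-PrNCO with Et3N gives 5-methyl-1,3-phenylene bis[N-(propan-2-yl)carbamate] F8.
- DBU and Et2NH in MeCN should remove only one carbamate, because the phenoxide released makes the remaining aryloxide a far poorer leaving group for the E1cB step; this gives 3-hydroxy-5-methylphenyl N-(propan-2-yl)carbamate F9.
- MOMCl with i-Pr2NEt in CH2Cl2 returns to the route at 11.

## Further compounds

F1 | step 9 | 2-{4-chloro-5-methoxy-3-(methoxymethoxy)-2-[3-(methoxymethoxy)-5-methylphenoxy]phenyl}-1,3-dioxolane | COc1cc(C2OCCO2)c(Oc2cc(C)cc(OCOC)c2)c(OCOC)c1Cl
F2 | step 4 | 3-(1,3-dioxolan-2-yl)-5-methoxyphenyl diethylcarbamate | CCN(CC)C(=O)Oc1cc(OC)cc(C2OCCO2)c1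
F3 | step 4 | 2-chloro-5-(1,3-dioxolan-2-yl)-3-methoxyphenyl diethylcarbamate | CCN(CC)C(=O)Oc1cc(C2OCCO2)cc(OC)c1Cl
F4 | step 4 | 2-chloro-5-(1,3-dioxolan-2-yl)-6-hydroxy-3-methoxyphenyl diethylcarbamate | CCN(CC)C(=O)Oc1c(O)c(C2OCCO2)cc(OC)c1Cl
F5 | step 4 | 3-chloro-6-(1,3-dioxolan-2-yl)-4-methoxybenzene-1,2-diol | COc1cc(C2OCCO2)c(O)c(O)c1Cl
F6 | step 11 | 2-[3-chloro-6-formyl-4-methoxy-2-(methoxymethoxy)phenoxy]-6-(methoxymethoxy)-4-methylbenzoic acid | COc1cc(C=O)c(Oc2cc(C)cc(OCOC)c2C(=O)O)c(OCOC)c1Cl
F7 | step 11 | 2-[2-carboxy-3-(methoxymethoxy)-5-methylphenoxy]-4-chloro-5-methoxy-3-(methoxymethoxy)benzoic acid | COc1cc(C(=O)O)c(Oc2cc(C)cc(OCOC)c2C(=O)O)c(OCOC)c1Cl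
F8 | step 5 | 5-methyl-1,3-phenylene bis[N-(propan-2-yl)carbamate] | Cc1cc(OC(=O)NC(C)C)cc(OC(=O)NC(C)C)c1
F9 | step 5 | 3-hydroxy-5-methylphenyl N-(propan-2-yl)carbamate | Cc1cc(O)cc(OC(=O)NC(C)C)c1
A1 | alternative 1 | methyl 7-[3-(benzyloxy)-2-(tert-butoxycarbonyl)-5-methylphenoxy]-2,4,6-trioxoheptanoate | COC(=O)C(=O)CC(=O)CC(=O)COc1cc(C)cc(OCc2ccccc2)c1C(=O)OC(C)(C)C
A2 | alternative 1 | methyl 2-[3-(benzyloxy)-2-(tert-butoxycarbonyl)-5-methylphenoxy]-3,5-dihydroxybenzoate | COC(=O)c1cc(O)cc(O)c1Oc1cc(C)cc(OCc2ccccc2)c1C(=O)OC(C)(C)C
A3 | alternative 2 | dimethyl 2-{1-[3-chloro-6-(1,3-dioxolan-2-yl)-4-methoxy-2-(methoxymethoxy)phenoxy]-3-methylbut-2-en-1-ylidene}propanedioate | COC(=O)C(C(=O)OC)=C(Oc1c(C2OCCO2)cc(OC)c(Cl)c1OCOC)C=C(C)C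
A4 | alternative 2 | methyl 2-[3-chloro-6-(1,3-dioxolan-2-yl)-4-methoxy-2-(methoxymethoxy)phenoxy]-6-hydroxy-4-methylbenzoate | COC(=O)c1c(O)cc(C)cc1Oc1c(C2OCCO2)cc(OC)c(Cl)c1OCOC
A5 | alternative 3 | methyl 3-[3-(benzyloxy)-2-(methoxycarbonyl)-5-methylphenoxy]-2-(diazoacetyl)prop-2-enoate | COC(=O)C(=COc1cc(C)cc(OCc2ccccc2)c1C(=O)OC)C(=O)C=[N+]=[N-]
A6 | alternative 3 | methoxy(trimethylsilyl)ethyne | COC#C[Si](C)(C)C
A7 | alternative 3 | methyl 2-[3-(benzyloxy)-2-(methoxycarbonyl)-5-methylphenoxy]-3-hydroxy-5-methoxy-4-(trimethylsilyl)benzoate | COC(=O)c1cc(OC)c([Si](C)(C)C)c(O)c1Oc1cc(C)cc(OCc2ccccc2)c1C(=O)OC
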